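**Retrosynthetic overview**

1. The two aryl ketone bonds (each carbonyl carbon to the 4-position of a resorcinol ring) are cut last; they come from a double Friedel–Crafts acylation of resorcinol with a phenol diacid that already holds rings A and B.
2. The strategy rests on ring B: the aryloxy carbon B3 and the hydroxyl carbon B4 are adjacent, and the chain carbon B1 is para to B4. This is the pattern of a [4+2] adduct of a 2-silyloxy-3-aryloxybuta-1,3-diene (B2–B3–B4–B5) with a 2-nitroalkene (B1, B6), so B1–B2 and B5–B6 are disconnected.
3. The nitro group steers the regiochemistry and then leaves as nitrous acid: the adduct is dehydrogenated to the enone, silylated to the dienol ether, and aromatised by elimination.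
4. The diene comes from methyl dihydroferulate by carbenoid O–H insertion, Horner–Wadsworth–Emmons methylenation and enol silylation; the nitroalkene comes from methyl 4-nitrobutanoate by Henry reaction and dehydration.
5. Ring order: ring A is bought, ring B is made by cycloaddition and aromatised, and the two resorcinol rings are attached at the end.

Key step: step 7

Remark on the chemistry: the tertiary nitro group of the cycloadduct has no acidified neighbouring hydrogen, so dehydrogenation is placed before the loss of nitrous acid; racemic compounds are drawn as one enantiomer; the carbons of ring B are numbered around the ring from the chain carbon B1 to B6, and positions on ring A are described in words relative to its methoxy group, its ether oxygen and its chain.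

**Route**

Step 1
Reactants: 1 3-(4-hydroxy-3-methoxyphenyl)propanoic acid
Product: 2 methyl 3-(4-hydroxy-3-methoxyphenyl)propanoate
Conditions: MeOH, H2SO4 (cat.), reflux
Reagents that add atoms: methanol, CO
Why: Fischer esterification of an unhindered aliphatic acid, which leaves the phenol free and masks the acid for the carbenoid and enolisation steps.

Step 2
Reactants: 2 methyl 3-(4-hydroxy-3-methoxyphenyl)propanoate; 3 dimethyl (1-diazo-2-oxopropyl)phosphonate
Product: 4 methyl 3-[4-[1-(dimethoxyphosphoryl)-2-oxopropoxy]-3-methoxyphenyl]propanoate (racemic)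
Conditions: Rh2(OAc)4 (1 mol %), PhMe, 80 °C, slow addition of 3
Reagents that add atoms: none
Why: Rhodium-carbenoid O–H insertion, in which the carbenoid formed from 3 by loss of dinitrogen is trapped by the phenol oxygen faster than by the arene, making the ring A oxygen–carbon bond and putting the phosphonate on the carbon that has to carry the methylene group.

Step 3
Reactants: 4 methyl 3-[4-[1-(dimethoxyphosphoryl)-2-oxopropoxy]-3-methoxyphenyl]propanoate
Product: 5 methyl 3-[3-methoxy-4-(3-oxobut-1-en-2-yloxy)phenyl]propanoate
Conditions: 37% aq. CH2O, K2CO3, THF, 0 °C → rt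
Reagents that add atoms: formaldehyde, C=O
Why: Horner–Wadsworth–Emmons olefination with formaldehyde at the doubly activated phosphonate carbon, so the terminal methylene is placed without any choice between the two enolisable sides that an aryloxyacetone would offer.

Step 4
Reactants: 5 methyl 3-[3-methoxy-4-(3-oxobut-1-en-2-yloxy)phenyl]propanoate
Product: 6 methyl 3-[4-[3-(tert-butyldimethylsilyloxy)buta-1,3-dien-2-yloxy]-3-methoxyphenyl]propanoate
Conditions: TBSOTf, Et3N, CH2Cl2, 0 °C
Reagents that add atoms: tert-butyldimethylsilyl trifluoromethanesulfonate, CC(C)(C)[Si](C)(C)OS(=O)(=O)C(F)(F)F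
Why: Soft enolisation of a methyl ketone with a silyl triflate and a tertiary amine; the methyl group is the only enolisable position of the ketone and the ester is not silylated under these conditions, so the 2-silyloxy diene should form with defined constitution.

Step 5
Reactants: 7 methyl 4-nitrobutanoate
Product: 8 methyl 5-hydroxy-4-nitropentanoate (racemic)
Conditions: (CH2O)n (0.8 equiv), Et3N (cat.), iPrOH, rt
Reagents that add atoms: formaldehyde (from paraformaldehyde), C=O
Why: Henry (nitroaldol) reaction of the nitronate with formaldehyde, held at the mono-adduct by a deficit of formaldehyde and catalytic base; the new stereocentre is racemic and disappears in the next step.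

Step 6
Reactants: 8 methyl 5-hydroxy-4-nitropentanoate
Product: 10 methyl 4-nitropent-4-enoate, via mesylate 9 (not isolated)
Conditions: MsCl, Et3N, CH2Cl2, −30 → 0 °C; used at once
Reagents that add atoms: none
Why: Mesylation of the primary alcohol and E1cB elimination through the nitronate, the standard dehydration of a 2-nitro alcohol to a 2-nitroalkene; low temperature and immediate use limit polymerisation and double-bond migration.

Step 7
Reactants: 6 methyl 3-[4-[3-(tert-butyldimethylsilyloxy)buta-1,3-dien-2-yloxy]-3-methoxyphenyl]propanoate; 10 methyl 4-nitropent-4-enoate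
Product: 11 methyl 3-[4-[[2-(tert-butyldimethylsilyloxy)-5-(3-methoxy-3-oxopropyl)-5-nitrocyclohex-1-en-1-yl]oxy]-3-methoxyphenyl]propanoate (racemic)
Conditions: PhMe, BHT (cat.), 25 → 60 °C, 10 in 1.5-fold excess
Reagents that add atoms: none
Why: The electron-rich diene 6 and the electron-poor nitroalkene 10 should combine in a concerted but asynchronous normal-electron-demand [4+2] cycloaddition, in which the bond from the diene terminus next to the silyloxy carbon (future B5) to the unsubstituted carbon of the nitroalkene (future B6) runs ahead of the B2–B1 bond. The closest known reaction type is the thermal Diels–Alder reaction of 2-silyloxybuta-1,3-dienes with 2-nitroalkenes, which gives 4-nitrocyclohexanone silyl enol ethers with the 1,4 orientation. Ring B closes as a six-membered carbocycle by intermolecular [4+2] cycloaddition, and the B3=B4 enediol diether double bond stays in place. The one new stereocentre, B1, forms without control as a racemate, which is acceptable because it becomes an sp2 carbon on aromatisation. The selectivity needed is regiochemical, B1 para to B4 and not to B3; it should be secured by the silyloxy group being a stronger donor than the aryloxy group, whose oxygen lone pair is shared with ring A, so that the largest HOMO coefficient sits on the terminus next to the silyloxy carbon, while the thermal, Lewis-acid-free conditions keep the nitroalkene acting as a 2π component and not as a heterodiene.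

Step 8
Reactants: 11 the nitrocyclohexene silyl enol ether adduct
Product: 12 methyl 3-[3-methoxy-4-[[3-(3-methoxy-3-oxopropyl)-3-nitro-6-oxocyclohex-1-en-1-yl]oxy]phenyl]propanoate (racemic; a 2-aryloxy-4-nitrocyclohex-2-enone)
Conditions: DDQ, 2,4,6-collidine, PhH, rt; aq. NaHCO3 work-up
Reagents that add atoms: none
Why: DDQ dehydrogenation of a silyl enol ether to the enone, in which the very electron-rich B3=B4 double bond is oxidised and a hydrogen is lost from B2, the only CH next to B3, while the quaternary nitro-bearing B1 is untouched.

Step 9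
Reactants: 12 the 2-aryloxy-4-nitrocyclohex-2-enone
Product: 14 methyl 3-[4-(tert-butyldimethylsilyloxy)-3-[2-methoxy-4-(3-methoxy-3-oxopropyl)phenoxy]phenyl]propanoate, via silyloxy diene 13 (not isolated)
Conditions: TBSOTf, Et3N, CH2Cl2, 0 °C → rt
Reagents that add atoms: tert-butyldimethylsilyl trifluoromethanesulfonate, CC(C)(C)[Si](C)(C)OS(=O)(=O)C(F)(F)F
Why: Soft enolisation toward B5, the only enolisable position, gives the 5-nitrocyclohexa-1,3-diene 13, from which the amine removes a B6 hydrogen as nitrite leaves B1 in an elimination driven by aromatisation, as in the known loss of nitrous acid from nitrocyclohexadiene cycloadducts; the B1 stereocentre is erased.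

Step 10
Reactants: 14 the aryl silyl ether diester
Product: 15 3-[4-[5-(2-carboxyethyl)-2-hydroxyphenoxy]-3-methoxyphenyl]propanoic acid
Conditions: LiOH, THF/MeOH/H2O, rt; then aq. HCl
Reagents that add atoms: lithium hydroxide, [Li+].[OH-]; water, O
Why: Saponification of both methyl esters, with hydroxide also cleaving the base-labile aryl silyl ether, so one operation frees the phenol and both acids while the aryl methyl ether and the diaryl ether are inert.

Step 11
Reactants: 15 the phenol diacid; 16 resorcinol (5 equiv)
Product: 17 verbenachalcone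
Conditions: BF3·OEt2 (solvent), 85 °C; then aq. NaOAc
Reagents that add atoms: none
Why: BF3-mediated Friedel–Crafts acylation of resorcinol by each carboxylic acid at the ring carbon para to one hydroxyl and ortho to the other, where the ortho-hydroxy ketone formed is held as a boron chelate against further acylation and the excess of resorcinol, a better nucleophile than rings A and B, works against indanone closure.

**Compound list**

1 | 3-(4-hydroxy-3-methoxyphenyl)propanoic acid | COc1cc(CCC(=O)O)ccc1O | starting material
2 | methyl 3-(4-hydroxy-3-methoxyphenyl)propanoate | COc1cc(CCC(=O)OC)ccc1O | intermediate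
3 | dimethyl (1-diazo-2-oxopropyl)phosphonate | CC(=O)C(=[N+]=[N-])P(=O)(OC)OC | starting material
4 | methyl 3-[4-[1-(dimethoxyphosphoryl)-2-oxopropoxy]-3-methoxyphenyl]propanoate (racemic, one enantiomer drawn) | COC(=O)CCc1ccc(O[C@H](C(C)=O)P(=O)(OC)OC)c(OC)c1 | intermediate
5 | methyl 3-[3-methoxy-4-(3-oxobut-1-en-2-yloxy)phenyl]propanoate | COC(=O)CCc1ccc(OC(=C)C(C)=O)c(OC)c1 | intermediate
6 | methyl 3-[4-[3-(tert-butyldimethylsilyloxy)buta-1,3-dien-2-yloxy]-3-methoxyphenyl]propanoate | C=C(O[Si](C)(C)C(C)(C)C)C(=C)Oc1ccc(CCC(=O)OC)cc1OC | intermediate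
7 | methyl 4-nitrobutanoate | COC(=O)CCC[N+](=O)[O-] | starting material
8 | methyl 5-hydroxy-4-nitropentanoate (racemic, one enantiomer drawn) | COC(=O)CC[C@@H](CO)[N+](=O)[O-] | intermediate
9 | methyl 5-(methylsulfonyloxy)-4-nitropentanoate (racemic, one enantiomer drawn) | COC(=O)CC[C@@H](COS(C)(=O)=O)[N+](=O)[O-] | intermediate (not isolated)
10 | methyl 4-nitropent-4-enoate | C=C(CCC(=O)OC)[N+](=O)[O-] | intermediate
11 | methyl 3-[4-[[2-(tert-butyldimethylsilyloxy)-5-(3-methoxy-3-oxopropyl)-5-nitrocyclohex-1-en-1-yl]oxy]-3-methoxyphenyl]propanoate (racemic, one enantiomer drawn) | COC(=O)CC[C@]1([N+](=O)[O-])CCC(O[Si](C)(C)C(C)(C)C)=C(Oc2ccc(CCC(=O)OC)cc2OC)C1 | intermediate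
12 | methyl 3-[3-methoxy-4-[[3-(3-methoxy-3-oxopropyl)-3-nitro-6-oxocyclohex-1-en-1-yl]oxy]phenyl]propanoate (racemic, one enantiomer drawn) | COC(=O)CC[C@]1([N+](=O)[O-])CCC(=O)C(Oc2ccc(CCC(=O)OC)cc2OC)=C1 | intermediate
13 | methyl 3-[4-[[6-(tert-butyldimethylsilyloxy)-3-(3-methoxy-3-oxopropyl)-3-nitrocyclohexa-1,5-dien-1-yl]oxy]-3-methoxyphenyl]propanoate (racemic, one enantiomer drawn) | COC(=O)CC[C@]1([N+](=O)[O-])CC=C(O[Si](C)(C)C(C)(C)C)C(Oc2ccc(CCC(=O)OC)cc2OC)=C1 | intermediate (not isolated)
14 | methyl 3-[4-(tert-butyldimethylsilyloxy)-3-[2-methoxy-4-(3-methoxy-3-oxopropyl)phenoxy]phenyl]propanoate | COC(=O)CCc1ccc(O[Si](C)(C)C(C)(C)C)c(Oc2ccc(CCC(=O)OC)cc2OC)c1 | intermediate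
15 | 3-[4-[5-(2-carboxyethyl)-2-hydroxyphenoxy]-3-methoxyphenyl]propanoic acid | COc1cc(CCC(=O)O)ccc1Oc1cc(CCC(=O)O)ccc1O | intermediate
16 | resorcinol | Oc1cccc(O)c1 | starting material
17 | verbenachalcone | COc1cc(CCC(=O)c2ccc(O)cc2O)ccc1Oc1cc(CCC(=O)c2ccc(O)cc2O)ccc1O | target

**Step count**

Total: 11 steps. Longest linear sequence: 9 steps (1, 2, 3, 4, 7, 8, 9, 10, 11).

**Steps most likely to fail**

Step 7. Regiocontrol between the two oxygen donors of the diene may be lost, the nitroalkene may add as a heterodiene across its C=C–N=O unit, or it may polymerise faster than it cycloadds. The fallback sets out from 2 and comes back at 15, and it makes the diaryl ether by copper catalysis in place of building ring B. Phenol 2 and commercial 4-(benzyloxy)-3-bromobenzaldehyde (CuI, N,N-dimethylglycine, Cs2CO3, dioxane, 90 °C, Ullmann coupling) should give the diaryl ether aldehyde F1. Horner–Wadsworth–Emmons olefination with trimethyl phosphonoacetate (NaH, THF) would give the cinnamate F2. Hydrogenation over Pd/C (H2, EtOAc/MeOH) would saturate the alkene and remove the benzyl group to give the phenol diester F3, and LiOH as in step 10 would give 15.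

Step 8. DDQ may abstract hydrogen unselectively (the benzylic positions of ring A, or B5 in place of B2), or the silyl enol ether may hydrolyse to the saturated ketone before it is oxidised. The fallback sets out from 11 and comes back at 15, and it removes the nitro group reductively and then dehydrogenates the ring with palladium and oxygen. Radical denitration of 11 (Bu3SnH, AIBN, PhMe, reflux) should give the denitrated silyl enol ether F4. Desilylation (TBAF, AcOH, THF) would give the 2-aryloxy-4-alkylcyclohexanone F5. Aerobic dehydrogenation of the cyclohexanone to the phenol (Pd(O2CCF3)2, 2-(dimethylamino)pyridine, TsOH, O2, DMSO, 80 °C) would give the phenol diester F3, and LiOH as in step 10 would give 15.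

Step 11. The activated acids may close onto the electron-rich rings A and B to give indanones, since the ring A carbon para to the methoxy group and the ring B carbon B6, para to the aryloxy group, each lie ortho to a chain; the free phenols may be O-acylated to oligomers, or the second acylation may stall. The fallback sets out from 14 and comes back at 17, and it makes the ketones by addition of an aryllithium to an N-methoxy-N-methylamide. Diester 14 with MeNH(OMe)·HCl and iPrMgCl (THF, −20 °C) should give the bis(N-methoxy-N-methylamide) F6. 1-Bromo-2,4-bis(methoxymethoxy)benzene F7, made from commercial 4-bromoresorcinol (MOMCl, iPr2NEt, CH2Cl2), would be converted with n-BuLi (THF, −78 °C) into 2,4-bis(methoxymethoxy)phenyllithium F8. Addition of F8 to F6 would give the protected bis-ketone F9, and TBAF in THF followed by HCl in MeOH at 50 °C would remove the silyl and methoxymethyl groups to give 17.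

**Further compounds**

F1 | step 7 | methyl 3-[4-[2-(benzyloxy)-5-formylphenoxy]-3-methoxyphenyl]propanoate | COC(=O)CCc1ccc(Oc2cc(C=O)ccc2OCc2ccccc2)c(OC)c1
F2 | step 7 | methyl (E)-3-[4-(benzyloxy)-3-[2-methoxy-4-(3-methoxy-3-oxopropyl)phenoxy]phenyl]prop-2-enoate | COC(=O)CCc1ccc(Oc2cc(/C=C/C(=O)OC)ccc2OCc2ccccc2)c(OC)c1
F3 | step 7 | methyl 3-[4-hydroxy-3-[2-methoxy-4-(3-methoxy-3-oxopropyl)phenoxy]phenyl]propanoate | COC(=O)CCc1ccc(O)c(Oc2ccc(CCC(=O)OC)cc2OC)c1
F4 | step 8 | methyl 3-[4-[[2-(tert-butyldimethylsilyloxy)-5-(3-methoxy-3-oxopropyl)cyclohex-1-en-1-yl]oxy]-3-methoxyphenyl]propanoate (racemic, one enantiomer drawn) | COC(=O)CC[C@@H]1CCC(O[Si](C)(C)C(C)(C)C)=C(Oc2ccc(CCC(=O)OC)cc2OC)C1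
F5 | step 8 | methyl 3-[3-methoxy-4-[[5-(3-methoxy-3-oxopropyl)-2-oxocyclohexyl]oxy]phenyl]propanoate (racemic mixture of diastereomers) | COC(=O)CCC1CCC(=O)C(Oc2ccc(CCC(=O)OC)cc2OC)C1
F6 | step 11 | 3-[4-(tert-butyldimethylsilyloxy)-3-[2-methoxy-4-[3-[methoxy(methyl)amino]-3-oxopropyl]phenoxy]phenyl]-N-methoxy-N-methylpropanamide | CON(C)C(=O)CCc1ccc(O[Si](C)(C)C(C)(C)C)c(Oc2ccc(CCC(=O)N(C)OC)cc2OC)c1
F7 | step 11 | 1-bromo-2,4-bis(methoxymethoxy)benzene | COCOc1ccc(Br)c(OCOC)c1
F8 | step 11 | 2,4-bis(methoxymethoxy)phenyllithium | [Li]c1ccc(OCOC)cc1OCOC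
F9 | step 11 | 1-[2,4-bis(methoxymethoxy)phenyl]-3-[4-[5-[3-[2,4-bis(methoxymethoxy)phenyl]-3-oxopropyl]-2-(tert-butyldimethylsilyloxy)phenoxy]-3-methoxyphenyl]propan-1-one | COCOc1ccc(C(=O)CCc2ccc(O[Si](C)(C)C(C)(C)C)c(Oc3ccc(CCC(=O)c4ccc(OCOC)cc4OCOC)cc3OC)c2)c(OCOC)c1
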